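## Analysis of the target

CNP0325426.1 is built from two naphthalene-derived halves joined by one ether oxygen. The numbering used here is: in the quinone half, C1 is the carbonyl next to the ethyl-bearing C2, C3 carries the ether oxygen, C4 is the second carbonyl, and ring B has hydroxyl groups on C5, C6 and C8 and hydrogen on C7. In the trione half (primed), C1′ and C2′ are the vicinal dione, C3′ is the quaternary carbon bearing ethyl and the ether oxygen, C4′ is the lone ketone, and the arene has hydroxyl groups on C5′, C7′ and C8′ and hydrogen on C6′.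

C3′ (S) is the only stereocenter. It has no α-hydrogen and cannot epimerise; it can be lost only by heterolysis of its C–O bond or by cleavage of the carbonyl array around it.

The C3–O–C3′ bridge is a vinylogous ester of a tertiary alcohol, so hydroxide and amines can cleave it at C3. The C1′/C2′/C4′ carbonyl array is open to retro-Claisen and benzilic-acid chemistry under base, and the six peri-chelated phenols are redox-active.

The synthesis is hard for three reasons: the hindered ether between a quaternary carbon and a quinone carbon, the same 1,2,4-trioxygenation pattern needed on two arenes in defined orientation, and the quaternary stereocenter.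

The strategy rests on ring B of the quinone half (C4a–C5–C6–C7–C8–C8a). Oxygen on C5, C6 and C8 with hydrogen on C7 is the pattern that a four-carbon vinylketene acetal oxygenated on three of its carbons delivers when it is annulated across C4a–C8a of a benzoquinone.

## Retrosynthetic reasoning

**Phenol unmasking.** Target 41 is traced to its hexamethyl ether 40. The free phenols would not survive the oxidations that build the trione, and in 40 the bridging ether is at its most robust, because C3′ is quaternary and flanked by two carbonyls. One Lewis-acid step then ends the route.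

**Vicinal dione.** The C1′/C2′ dione of 40 comes from the cis-diol 39 and this from the ring alkene C1′=C2′ of naphthalenone 38. That alkene is an electron-rich styrene, far more reactive to osmium than the tetrasubstituted quinone double bond, so the oxidation level is raised only where needed.

**C4′–C4a′ bond.** Ring closure of 38 is cut between the ketone carbon C4′ and the arene carbon C4a′, back to the Z-alkenoic acid 36. C4a′ is the only free position ortho to the side chain and lies ortho and para to two methoxy groups, so a mild intramolecular Friedel–Crafts acylation should suffice. The Z geometry comes from semihydrogenation of alkyne acid 34, and the acid from tert-butyl ester 32. The ester is tert-butyl because a hindered ester must be removed in the presence of a base-labile vinylogous ester, which rules out saponification.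

**Ring B of the quinone half (key disconnection).** Trimethyl ether 32 comes from dihydroxy-methoxy-naphthoquinone 31 by O-methylation. In 31 the bonds C4a–C5 and C8a–C8 are cut, giving bromobenzoquinone 24 and the bis(silyloxy)diene 27. This builds the whole trioxygenated arene in one step from an acyclic acetoacetate. The forward reaction must deliver one orientation only; that is assigned to the bromine on C6 of 24, the carbon that becomes C8a.

**Bromoquinone.** Quinone 24 is traced through bromophenol 22 to the mono-silylated hydroquinone 21, and 21 to the 4-vinylcyclobutenone 18 by thermal ring expansion. Silylating the carbinol oxygen of 18 leaves the two hydroquinone oxygens of 21 differentiated. The free hydroxyl on C1 then directs an electrophilic bromine source to C6, its only open ortho position.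

**Ether bond.** Cyclobutenone 18 comes from squarate ester 16 by vinyl addition. The hindered C3–O bond of 16 is cut to the tertiary alcohol 10 and the vinylogous acid chloride 15. The ether is thus made by acyl-substitution-type chemistry on the most electrophilic acceptor available, before any quinone exists.

**Squarate fragment.** Chloride 15 derives from hydroxy compound 14, isopropyl ester 13 and diisopropyl squarate 11 by ethyl addition, hydrolysis and chlorination.

**Stereocenter.** Alcohol 10 is cut at the bond between C3′ and the alkyne carbon, giving aryl alkyne 7 and keto ester 9 (from acid 8). A catalytic enantioselective alkynylation sets the only stereocenter early, on small molecules. Alkyne 7 comes from aryl bromide 4 and silylacetylene 5 through 6; bromide 4 comes from aldehyde 1 through phenol 3.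

**Diene.** Diene 27 comes from methyl 4-methoxyacetoacetate 25 by two successive silylations through 26.

## Alternatives that were turned down

**Alternative 1:** Both C–O bonds at C3′ are disconnected, leading back to the symmetric bis(2-ethyl-5,6,8-trimethoxy-1,4-naphthoquinon-3-yl) ether A1. In the forward step a chiral dioxirane would epoxidise the C2=C3 double bond of one ring. The epoxide would open at the acetal carbon, the new alkoxide on the ethyl-bearing carbon would take over the second quinonyl group through a spiro intermediate, and the former ether oxygen would become a carbonyl. The product is the hexamethyl ether A2, identical with 40.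
- For: it is by far the shortest plan, both halves come from one naphthoquinone, and stereocenter, ether and oxidation level arise together.
- Against: the double bond is tetrasubstituted and sits inside a quinone, which an electrophilic dioxirane attacks poorly. Face selection on a flat quinone has no close model for high enantioselectivity. The intermediate can collapse in other ways (hydrolysis, ring contraction, attack on the second ring). A1 itself is a moisture-sensitive vinylogous anhydride.
- Comparison: Alternative 1 is clearly stronger on step economy. The chosen strategy offers instead a stereocenter set by a precedented catalytic addition and an ether formed with unambiguous connectivity.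

**Alternative 2:** The bond between the carbinol carbon and the adjacent aryl ketone carbon is disconnected, leading to keto aldehyde A3, 3,4,6-trimethoxy-2-(3-oxopentyl)benzaldehyde. An N-heterocyclic carbene turns the aldehyde into an acyl anion equivalent that adds to the ethyl ketone, giving hydroxy tetralone A4 as a single enantiomer.
- For: intramolecular aldehyde–ketone benzoin closures to six-membered tertiary ketols are well established and highly enantioselective, and A3 is simple. On the stereocenter this plan is at least as strong as the chosen one.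
- Against: A4 has two methylene groups where the target has the vicinal dione, so two carbon oxidations next to an electron-rich arene are needed. The hindered ketol oxygen must then be joined to a quinone carbon under basic conditions, where ketols rearrange or revert.
- Comparison: the hardest bond of the molecule is postponed to the least favourable stage. The chosen strategy forms it early on a squaric chloride and meets the dione by alkene oxidation.

**Alternative 3:** The quinone ring of the quinone half is disconnected at C1–C8a, leading to the 4-aryl-4-hydroxycyclobutenone A5, the ethyl-ester counterpart of the adduct of an aryllithium from 4 with a squarate ester of type 16. Heating opens A5 to a dienylketene whose ketene carbon bonds to the one free ortho carbon of the aryl group, giving naphthalene-1,4-diol A6.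
- For: the chemistry is fully precedented, the same aryl bromide serves both halves, regiochemistry is fixed by the single free ortho position, and no bromination, diene or methylation is needed. It is about five steps shorter and stronger on precedent.
- Against: electrocyclisation onto an arene needs a higher temperature than onto a vinyl group, with the tertiary propargylic vinyl ether present. The ortho-methoxy aryllithium must add next to the bulky alkoxy-bearing carbon.
- Comparison: the chosen strategy offers a milder ring expansion, a ring B assembled from an inexpensive acetoacetate with its three oxygens differentiated (C5 methoxy, C6 and C8 hydroxyl), and a bromoquinone that can take other dienes. The chemistry of Alternative 3 is kept as the fallback for the key step.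

Key step: step 17

Remark on the chemistry: the carboxyl group is carried as a tert-butyl ester in place of an ethyl ester; 3-bromo-4,5-dimethoxybenzaldehyde (the O-methyl ether of 5-bromovanillin) and 2-oxobutanoic acid are taken as commercial; in step 6 the antipode of the amino alcohol ligand is the one that delivers the R alcohol.

## Route

**Step 1**
Reactants: 1 3-bromo-4,5-dimethoxybenzaldehyde
Product: 3 3-bromo-4,5-dimethoxyphenol, via aryl formate 2 (not isolated)
Conditions: mCPBA, CH2Cl2, rt; then K2CO3 (cat.), MeOH, rt
Reagents that add atoms: 3-chloroperoxybenzoic acid, OOC(=O)c1cccc(Cl)c1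
Why: Baeyer–Villiger oxidation; the aryl group, activated by its para methoxy group, migrates in preference to hydrogen to give formate 2, which methanolysis converts to the phenol. The aryl bromide and the ethers are inert.

**Step 2**
Reactants: 3 3-bromo-4,5-dimethoxyphenol
Product: 4 1-bromo-2,3,5-trimethoxybenzene
Conditions: MeI, K2CO3, acetone, reflux
Reagents that add atoms: iodomethane, CI
Why: Williamson O-methylation of the phenoxide; no other nucleophilic site is present.

**Step 3**
Reactants: 4 1-bromo-2,3,5-trimethoxybenzene; 5 ethynyltrimethylsilane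
Product: 6 trimethyl[(2,3,5-trimethoxyphenyl)ethynyl]silane
Conditions: Pd(PPh3)2Cl2 (3 mol %), CuI (6 mol %), Et3N, DMF, 80 °C, sealed vessel
Reagents that add atoms: none
Why: Sonogashira coupling; the electron-rich, ortho-substituted bromide needs heating, and the silyl group blocks the second alkyne terminus.

**Step 4**
Reactants: 6 trimethyl[(2,3,5-trimethoxyphenyl)ethynyl]silane
Product: 7 1-ethynyl-2,3,5-trimethoxybenzene
Conditions: K2CO3 (cat.), MeOH, rt
Reagents that add atoms: none
Why: Methoxide-induced protodesilylation of an alkynylsilane, a routine C–Si cleavage.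

**Step 5**
Reactants: 8 2-oxobutanoic acid
Product: 9 tert-butyl 2-oxobutanoate
Conditions: tert-butyl 2,2,2-trichloroacetimidate, CH2Cl2/cyclohexane, rt
Reagents that add atoms: tert-butyl 2,2,2-trichloroacetimidate, CC(C)(C)OC(=N)C(Cl)(Cl)Cl
Why: Acid-promoted tert-butylation with the trichloroacetimidate; the keto acid is acidic enough to activate the imidate itself, and no base is present that could start aldol reactions.

**Step 6**
Reactants: 7 1-ethynyl-2,3,5-trimethoxybenzene; 9 tert-butyl 2-oxobutanoate
Product: 10 tert-butyl (R)-2-ethyl-2-hydroxy-4-(2,3,5-trimethoxyphenyl)but-3-ynoate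
Conditions: Zn(OTf)2 (20 mol %), (1S,2S)-3-(tert-butyldimethylsilyloxy)-2-(dimethylamino)-1-(4-nitrophenyl)propan-1-ol or its (1R,2R) antipode (22 mol %), Et3N (30 mol %), toluene, 50 °C
Reagents that add atoms: none
Why: Catalytic enantioselective alkynylation of an α-keto ester; the zinc acetylide formed from 7 adds to the ester-activated ketone inside the chiral amino-alkoxide complex. The ligand selects the ketone face and so sets the R quaternary carbinol, helped by the large difference between the ethyl and tert-butoxycarbonyl flanks.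

**Step 7**
Reactants: 11 3,4-diisopropoxycyclobut-3-ene-1,2-dione (diisopropyl squarate)
Product: 13 3-ethyl-4-isopropoxycyclobut-3-ene-1,2-dione, via hydroxy adduct 12 (not isolated)
Conditions: EtMgBr, THF, –78 °C; NH4Cl (aq); then 12 M HCl (cat.), CH2Cl2, rt
Reagents that add atoms: ethylmagnesium bromide, CC[Mg]Br
Why: 1,2-Addition to one squarate carbonyl at low temperature, then acid-induced loss of propan-2-ol from 12 with carbonyl transposition; this is the standard entry to 3-alkyl-4-alkoxycyclobutenediones.

**Step 8**
Reactants: 13 3-ethyl-4-isopropoxycyclobut-3-ene-1,2-dione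
Product: 14 3-ethyl-4-hydroxycyclobut-3-ene-1,2-dione
Conditions: 6 M HCl, THF, 50 °C
Reagents that add atoms: water, O
Why: Acid hydrolysis of a vinylogous ester by addition–elimination of water at the alkoxy-bearing carbon.

**Step 9**
Reactants: 14 3-ethyl-4-hydroxycyclobut-3-ene-1,2-dione
Product: 15 3-chloro-4-ethylcyclobut-3-ene-1,2-dione
Conditions: (COCl)2, DMF (cat.), CH2Cl2, 0 °C → rt
Reagents that add atoms: oxalyl chloride, ClC(=O)C(=O)Cl
Why: Conversion of a vinylogous carboxylic acid into the vinylogous acid chloride by Vilsmeier-type activation; 15 is used without storage.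

**Step 10**
Reactants: 10 tert-butyl (R)-2-ethyl-2-hydroxy-4-(2,3,5-trimethoxyphenyl)but-3-ynoate; 15 3-chloro-4-ethylcyclobut-3-ene-1,2-dione
Product: 16 tert-butyl (R)-2-ethyl-2-[(2-ethyl-3,4-dioxocyclobut-1-en-1-yl)oxy]-4-(2,3,5-trimethoxyphenyl)but-3-ynoate
Conditions: NaH, THF, 0 °C; then 15, –78 → 0 °C
Reagents that add atoms: none
Why: Addition–elimination of the tertiary alkoxide at the chlorine-bearing carbon of a vinylogous acid chloride, the most electrophilic acceptor available for this hindered oxygen. Only the O–H bond of 10 reacts, so the stereocenter is untouched.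

**Step 11**
Reactants: 16 tert-butyl (R)-2-ethyl-2-[(2-ethyl-3,4-dioxocyclobut-1-en-1-yl)oxy]-4-(2,3,5-trimethoxyphenyl)but-3-ynoate
Product: 18 tert-butyl (2R)-2-ethyl-2-{[2-ethyl-3-oxo-4-(triethylsilyloxy)-4-vinylcyclobut-1-en-1-yl]oxy}-4-(2,3,5-trimethoxyphenyl)but-3-ynoate (both epimers at the ring carbinol carbon), via bromomagnesium alkoxide 17 (not isolated)
Conditions: CH2=CHMgBr, THF, –78 °C; then Et3SiOTf, –78 → –20 °C
Reagents that add atoms: vinylmagnesium bromide, C=C[Mg]Br; triethylsilyl trifluoromethanesulfonate, CC[Si](CC)(CC)OS(=O)(=O)C(F)(F)F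
Why: The Grignard reagent adds to the ketone-like carbonyl next to the alkoxy-bearing carbon, because the other carbonyl is a deactivated vinylogous ester and the tert-butyl ester is too hindered at –78 °C. The silyl triflate caps the oxygen that must later be told apart from its partner; the new ring stereocenter is uncontrolled and is lost in step 12.

**Step 12**
Reactants: 18 the 4-vinyl-4-(triethylsilyloxy)cyclobutenone
Product: 21 tert-butyl (R)-2-ethyl-2-[2-ethyl-3-hydroxy-6-(triethylsilyloxy)phenoxy]-4-(2,3,5-trimethoxyphenyl)but-3-ynoate, via dienylketene 19 (not isolated), via cyclohexadienone 20 (not isolated)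
Conditions: toluene (degassed), 110 °C
Reagents that add atoms: none
Why: Thermal cyclobutenone ring expansion (Moore rearrangement): 4π ring opening to ketene 19, 6π electrocyclisation to 20 and tautomerisation to the phenol. The silyl group stays on the former carbinol oxygen, so the hydroxyl next to the ethyl-bearing carbon emerges free.

**Step 13**
Reactants: 21 the mono-silylated hydroquinone
Product: 22 tert-butyl (R)-2-[4-bromo-2-ethyl-3-hydroxy-6-(triethylsilyloxy)phenoxy]-2-ethyl-4-(2,3,5-trimethoxyphenyl)but-3-ynoate
Conditions: NBS (1.0 equiv), iPr2NH (10 mol %), CH2Cl2, –78 → 0 °C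
Reagents that add atoms: N-bromosuccinimide, BrN1C(=O)CCC1=O
Why: Electrophilic aromatic bromination ortho to the free phenol; C6 is the only open position ortho to the hydroxyl and is also para to the alkoxy group. Amine-catalysed conditions at low temperature favour a phenol over the methoxyarene ring.

**Step 14**
Reactants: 22 the bromophenol silyl ether
Product: 24 tert-butyl (R)-2-[(6-bromo-2-ethyl-1,4-benzoquinon-3-yl)oxy]-2-ethyl-4-(2,3,5-trimethoxyphenyl)but-3-ynoate, via bromohydroquinone 23 (not isolated)
Conditions: Bu4NF, AcOH, THF, 0 °C; then MnO2, CH2Cl2, rt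
Reagents that add atoms: none
Why: Buffered fluoride cleaves the aryl silyl ether, and MnO2 oxidises the hydroquinone to the quinone under conditions too mild to touch the trimethoxyaryl alkyne. Bromine now sits on C6, next to the C1 carbonyl.

**Step 15**
Reactants: 25 methyl 4-methoxyacetoacetate
Product: 26 methyl 4-methoxy-3-(trimethylsilyloxy)but-2-enoate
Conditions: Me3SiCl, Et3N, hexane, rt
Reagents that add atoms: chlorotrimethylsilane, C[Si](C)(C)Cl
Why: Soft enolisation and O-silylation of a β-keto ester towards the conjugated enol ether.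

**Step 16**
Reactants: 26 methyl 4-methoxy-3-(trimethylsilyloxy)but-2-enoate
Product: 27 1,4-dimethoxy-1,3-bis(trimethylsilyloxy)buta-1,3-diene (mixture of geometric isomers)
Conditions: LiN(iPr)2, THF, –78 °C; then Me3SiCl, –78 °C → rt
Reagents that add atoms: chlorotrimethylsilane, C[Si](C)(C)Cl
Why: γ-Deprotonation of the silyloxy crotonate and O-silylation of the ester dienolate, the standard preparation of 1-alkoxy-1,3-bis(silyloxy)dienes; 27 is used crude.

**Step 17** (key step)
Reactants: 24 the bromobenzoquinone; 27 1,4-dimethoxy-1,3-bis(trimethylsilyloxy)buta-1,3-diene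
Product: 31 tert-butyl (R)-2-ethyl-2-[(2-ethyl-6,8-dihydroxy-5-methoxy-1,4-naphthoquinon-3-yl)oxy]-4-(2,3,5-trimethoxyphenyl)but-3-ynoate, via bromo cycloadduct 28 (not isolated), via dihydronaphthoquinone 29 (not isolated), via bis(silyl) ether 30 (not isolated)
Conditions: 27 (2.5 equiv), 2,6-lutidine (1.2 equiv), CH2Cl2, –40 °C → rt; then 0.5 M HCl, THF, 0 °C
Reagents that add atoms: none
Why: The electron-rich vinylketene acetal 27 adds to the only electron-poor, open double bond of 24 (C5=C6), either by an asynchronous [4+2] cycloaddition or by Mukaiyama–Michael addition followed by ring closure, with its methoxy-bearing terminus on the unsubstituted C5 and its acetal carbon on the brominated C6. The closest known reaction type is the regiospecific Diels–Alder benzannulation of 1-alkoxy-1,3-bis(silyloxy)butadienes with halobenzoquinones and halonaphthoquinones. The one ring formed, the six-membered carbocyclic ring B, closes intermolecularly in the [4+2] mode, or in the stepwise reading by 6-exo-trig attack of the bromo enolate on the silyloxy oxocarbenium carbon. The three sp3 centers of adduct 28 are lost again, so no stereocenter is created, and the quaternary carbinol center, remote from the reacting alkene, is not touched. Base-assisted loss of HBr restores the quinone double bond (29), 1,4-elimination of methanol from the acetal carbon and the C5 hydrogen gives arene 30 without any oxidant, and dilute acid removes both silyl groups. The selectivity needed is the orientation of the diene; the bromine on C6 secures it by sending the acetal carbon to C6 and the nucleophilic terminus to C5, so that oxygen arrives on C5, C6 and C8 and hydrogen on C7. The alkoxy group makes the C1 carbonyl a vinylogous ester and would by itself favour the opposite orientation, but halogen control is known to override comparable bias, and a twisted tertiary alkoxy group is a weak donor. The C2=C3 double bond is tetrasubstituted and donor-substituted and the aryl alkyne is electron-rich, so neither competes for the diene.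

**Step 18**
Reactants: 31 the 6,8-dihydroxy-5-methoxynaphthoquinone
Product: 32 tert-butyl (R)-2-ethyl-2-[(2-ethyl-5,6,8-trimethoxy-1,4-naphthoquinon-3-yl)oxy]-4-(2,3,5-trimethoxyphenyl)but-3-ynoate
Conditions: MeI (excess), Cs2CO3, DMF, rt → 40 °C
Reagents that add atoms: iodomethane, CI
Why: O-Methylation of both phenols; the chelated C8 hydroxyl reacts more slowly, hence excess reagent and gentle warming. Any isomeric methyl ether left by the aromatisation converges on 32 here.

**Step 19**
Reactants: 32 the trimethoxynaphthoquinone tert-butyl ester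
Product: 34 (R)-2-ethyl-2-[(2-ethyl-5,6,8-trimethoxy-1,4-naphthoquinon-3-yl)oxy]-4-(2,3,5-trimethoxyphenyl)but-3-ynoic acid, via trimethylsilyl ester 33 (not isolated)
Conditions: Me3SiOTf, 2,6-lutidine, CH2Cl2, 0 °C → rt; then pH 4 buffer
Reagents that add atoms: none
Why: Silyl-triflate cleavage of a tert-butyl ester: O-silylation, loss of the tert-butyl cation as isobutene, and hydrolysis of silyl ester 33 on work-up. The method is non-hydrolytic and buffered, so the base-labile vinylogous ester and the alkyne are spared.

**Step 20**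
Reactants: 34 the alkynoic acid
Product: 36 (2R,3Z)-2-ethyl-2-[(2-ethyl-5,6,8-trimethoxy-1,4-naphthoquinon-3-yl)oxy]-4-(2,3,5-trimethoxyphenyl)but-3-enoic acid, via hydroquinone 35 (not isolated)
Conditions: H2 (1 atm), Pd/CaCO3 poisoned with Pb(OAc)2, quinoline, EtOAc, rt; then air
Reagents that add atoms: none
Why: cis-Semihydrogenation of the alkyne on poisoned palladium gives the Z alkene that the ring closure needs. The quinone is expected to be reduced to hydroquinone 35 in passing and to return on exposure to air.

**Step 21**
Reactants: 36 the Z-alkenoic acid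
Product: 38 (R)-2-ethyl-2-[(2-ethyl-5,6,8-trimethoxy-1,4-naphthoquinon-3-yl)oxy]-5,6,8-trimethoxynaphthalen-1(2H)-one, via mixed anhydride 37 (not isolated)
Conditions: (CF3CO)2O, CH2Cl2, 0 °C → rt
Reagents that add atoms: none
Why: Intramolecular Friedel–Crafts acylation through the mixed trifluoroacetic anhydride; the acyl carbon attacks the only free position ortho to the alkenyl group, which is ortho and para to methoxy groups, and closes a six-membered ring (bond C4′–C4a′). The quaternary carbon has no α-hydrogen, so neither a ketene nor epimerisation is possible.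

**Step 22**
Reactants: 38 the naphthalenone
Product: 39 (2R)-2-ethyl-2-[(2-ethyl-5,6,8-trimethoxy-1,4-naphthoquinon-3-yl)oxy]-3,4-dihydroxy-5,6,8-trimethoxy-3,4-dihydronaphthalen-1(2H)-one (cis-diol, both diastereomers)
Conditions: OsO4 (5 mol %), N-methylmorpholine N-oxide, acetone/H2O, rt
Reagents that add atoms: osmium tetroxide, O=[Os](=O)(=O)=O; N-methylmorpholine N-oxide, C[N+]1([O-])CCOCC1
Why: Catalytic syn-dihydroxylation of the electron-rich styrenic ring alkene; the quinone double bond is tetrasubstituted and electron-poor and is left alone. The two new carbinol centers are uncontrolled and are removed in step 23.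

**Step 23**
Reactants: 39 the cis-diol
Product: 40 (S)-3-ethyl-3-[(2-ethyl-5,6,8-trimethoxy-1,4-naphthoquinon-3-yl)oxy]-5,7,8-trimethoxynaphthalene-1,2,4(3H)-trione
Conditions: (COCl)2, DMSO, CH2Cl2, –78 °C; then Et3N, –78 → 0 °C
Reagents that add atoms: none
Why: Swern oxidation of both secondary alcohols gives the vicinal dione without C–C cleavage. The quaternary carbon has no α-hydrogen, so the amine cannot enolise it; the descriptor changes to S by priority only.

**Step 24**
Reactants: 40 the hexamethyl ether
Product: 41 (S)-3-ethyl-3-[(2-ethyl-5,6,8-trihydroxy-1,4-naphthoquinon-3-yl)oxy]-5,7,8-trihydroxynaphthalene-1,2,4(3H)-trione (CNP0325426.1)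
Conditions: BBr3 (excess), CH2Cl2, –78 °C → rt; then H2O
Reagents that add atoms: none
Why: Lewis-acid cleavage of the six aryl methyl ethers, chelation-assisted at the four peri positions and by bromide attack at methyl for the other two. The bridging ether resists because its alkyl carbon is quaternary and flanked by two carbonyls, which excludes both displacement and ionisation.

## Compound list

1 | 3-bromo-4,5-dimethoxybenzaldehyde | COc1cc(C=O)cc(Br)c1OC | starting material
2 | 3-bromo-4,5-dimethoxyphenyl formate | COc1cc(OC=O)cc(Br)c1OC | intermediate (not isolated)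
3 | 3-bromo-4,5-dimethoxyphenol | COc1cc(O)cc(Br)c1OC | intermediate
4 | 1-bromo-2,3,5-trimethoxybenzene | COc1cc(Br)c(OC)c(OC)c1 | intermediate
5 | ethynyltrimethylsilane | C#C[Si](C)(C)C | starting material
6 | trimethyl[(2,3,5-trimethoxyphenyl)ethynyl]silane | COc1cc(C#C[Si](C)(C)C)c(OC)c(OC)c1 | intermediate
7 | 1-ethynyl-2,3,5-trimethoxybenzene | COc1cc(C#C)c(OC)c(OC)c1 | intermediate
8 | 2-oxobutanoic acid | CCC(=O)C(=O)O | starting material
9 | tert-butyl 2-oxobutanoate | CCC(=O)C(=O)OC(C)(C)C | intermediate
10 | tert-butyl (R)-2-ethyl-2-hydroxy-4-(2,3,5-trimethoxyphenyl)but-3-ynoate | O[C@](C(=O)OC(C)(C)C)(CC)C#Cc1cc(OC)cc(OC)c1OC | intermediate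
11 | 3,4-diisopropoxycyclobut-3-ene-1,2-dione (diisopropyl squarate) | CC(C)OC1=C(OC(C)C)C(=O)C1=O | starting material
12 | 4-ethyl-4-hydroxy-2,3-diisopropoxycyclobut-2-en-1-one (racemic) | CCC1(O)C(OC(C)C)=C(OC(C)C)C1=O | intermediate (not isolated)
13 | 3-ethyl-4-isopropoxycyclobut-3-ene-1,2-dione | CCC1=C(OC(C)C)C(=O)C1=O | intermediate
14 | 3-ethyl-4-hydroxycyclobut-3-ene-1,2-dione | CCC1=C(O)C(=O)C1=O | intermediate
15 | 3-chloro-4-ethylcyclobut-3-ene-1,2-dione | CCC1=C(Cl)C(=O)C1=O | intermediate
16 | tert-butyl (R)-2-ethyl-2-[(2-ethyl-3,4-dioxocyclobut-1-en-1-yl)oxy]-4-(2,3,5-trimethoxyphenyl)but-3-ynoate | CCC1=C(O[C@](C(=O)OC(C)(C)C)(CC)C#Cc2cc(OC)cc(OC)c2OC)C(=O)C1=O | intermediate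
17 | bromomagnesium alkoxide of the vinyl adduct of 16 (both epimers at the ring carbinol carbon) | CCC1=C(O[C@](C(=O)OC(C)(C)C)(CC)C#Cc2cc(OC)cc(OC)c2OC)C(C=C)(O[Mg]Br)C1=O | intermediate (not isolated)
18 | tert-butyl (2R)-2-ethyl-2-{[2-ethyl-3-oxo-4-(triethylsilyloxy)-4-vinylcyclobut-1-en-1-yl]oxy}-4-(2,3,5-trimethoxyphenyl)but-3-ynoate (both epimers at the ring carbinol carbon) | CCC1=C(O[C@](C(=O)OC(C)(C)C)(CC)C#Cc2cc(OC)cc(OC)c2OC)C(C=C)(O[Si](CC)(CC)CC)C1=O | intermediate
19 | dienylketene from ring opening of 18 | CCC(=C=O)C(O[C@](C(=O)OC(C)(C)C)(CC)C#Cc1cc(OC)cc(OC)c1OC)=C(O[Si](CC)(CC)CC)C=C | intermediate (not isolated)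
20 | 2-ethyl-3-alkoxy-4-(triethylsilyloxy)cyclohexa-2,4-dien-1-one from 19 | CCC1=C(O[C@](C(=O)OC(C)(C)C)(CC)C#Cc2cc(OC)cc(OC)c2OC)C(O[Si](CC)(CC)CC)=CCC1=O | intermediate (not isolated)
21 | tert-butyl (R)-2-ethyl-2-[2-ethyl-3-hydroxy-6-(triethylsilyloxy)phenoxy]-4-(2,3,5-trimethoxyphenyl)but-3-ynoate | CCc1c(O)ccc(O[Si](CC)(CC)CC)c1O[C@](C(=O)OC(C)(C)C)(CC)C#Cc2cc(OC)cc(OC)c2OC | intermediate
22 | tert-butyl (R)-2-[4-bromo-2-ethyl-3-hydroxy-6-(triethylsilyloxy)phenoxy]-2-ethyl-4-(2,3,5-trimethoxyphenyl)but-3-ynoate | CCc1c(O)c(Br)cc(O[Si](CC)(CC)CC)c1O[C@](C(=O)OC(C)(C)C)(CC)C#Cc2cc(OC)cc(OC)c2OC | intermediate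
23 | tert-butyl (R)-2-(4-bromo-2-ethyl-3,6-dihydroxyphenoxy)-2-ethyl-4-(2,3,5-trimethoxyphenyl)but-3-ynoate | CCc1c(O)c(Br)cc(O)c1O[C@](C(=O)OC(C)(C)C)(CC)C#Cc2cc(OC)cc(OC)c2OC | intermediate (not isolated)
24 | tert-butyl (R)-2-[(6-bromo-2-ethyl-1,4-benzoquinon-3-yl)oxy]-2-ethyl-4-(2,3,5-trimethoxyphenyl)but-3-ynoate | CCC1=C(O[C@](C(=O)OC(C)(C)C)(CC)C#Cc2cc(OC)cc(OC)c2OC)C(=O)C=C(Br)C1=O | intermediate (key-step precursor)
25 | methyl 4-methoxyacetoacetate | COCC(=O)CC(=O)OC | starting material
26 | methyl 4-methoxy-3-(trimethylsilyloxy)but-2-enoate | COCC(O[Si](C)(C)C)=CC(=O)OC | intermediate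
27 | 1,4-dimethoxy-1,3-bis(trimethylsilyloxy)buta-1,3-diene (mixture of geometric isomers) | COC=C(O[Si](C)(C)C)C=C(OC)O[Si](C)(C)C | intermediate (key-step precursor)
28 | bromo cycloadduct of 24 and 27 (mixture of stereoisomers at the ring sp3 carbons) | CCC1=C(O[C@](C(=O)OC(C)(C)C)(CC)C#Cc2cc(OC)cc(OC)c2OC)C(=O)C3C(OC)C(O[Si](C)(C)C)=CC(OC)(O[Si](C)(C)C)C3(Br)C1=O | intermediate (not isolated)
29 | 5,8-dihydronaphthoquinone after loss of HBr (mixture of stereoisomers at C5 and C8) | CCC1=C(O[C@](C(=O)OC(C)(C)C)(CC)C#Cc2cc(OC)cc(OC)c2OC)C(=O)C3=C(C1=O)C(OC)(O[Si](C)(C)C)C=C(O[Si](C)(C)C)C3OC | intermediate (not isolated)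
30 | 6,8-bis(trimethylsilyl) ether of 31 | CCC1=C(O[C@](C(=O)OC(C)(C)C)(CC)C#Cc2cc(OC)cc(OC)c2OC)C(=O)c3c(OC)c(O[Si](C)(C)C)cc(O[Si](C)(C)C)c3C1=O | intermediate (not isolated)
31 | tert-butyl (R)-2-ethyl-2-[(2-ethyl-6,8-dihydroxy-5-methoxy-1,4-naphthoquinon-3-yl)oxy]-4-(2,3,5-trimethoxyphenyl)but-3-ynoate | CCC1=C(O[C@](C(=O)OC(C)(C)C)(CC)C#Cc2cc(OC)cc(OC)c2OC)C(=O)c3c(OC)c(O)cc(O)c3C1=O | intermediate (key-step product)
32 | tert-butyl (R)-2-ethyl-2-[(2-ethyl-5,6,8-trimethoxy-1,4-naphthoquinon-3-yl)oxy]-4-(2,3,5-trimethoxyphenyl)but-3-ynoate | CCC1=C(O[C@](C(=O)OC(C)(C)C)(CC)C#Cc2cc(OC)cc(OC)c2OC)C(=O)c3c(OC)c(OC)cc(OC)c3C1=O | intermediate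
33 | trimethylsilyl ester of 34 | CCC1=C(O[C@](C(=O)O[Si](C)(C)C)(CC)C#Cc2cc(OC)cc(OC)c2OC)C(=O)c3c(OC)c(OC)cc(OC)c3C1=O | intermediate (not isolated)
34 | (R)-2-ethyl-2-[(2-ethyl-5,6,8-trimethoxy-1,4-naphthoquinon-3-yl)oxy]-4-(2,3,5-trimethoxyphenyl)but-3-ynoic acid | CCC1=C(O[C@](C(=O)O)(CC)C#Cc2cc(OC)cc(OC)c2OC)C(=O)c3c(OC)c(OC)cc(OC)c3C1=O | intermediate
35 | (2R,3Z)-2-ethyl-2-[(2-ethyl-1,4-dihydroxy-5,6,8-trimethoxynaphthalen-3-yl)oxy]-4-(2,3,5-trimethoxyphenyl)but-3-enoic acid | CCc1c(O[C@](C(=O)O)(CC)/C=C\c2cc(OC)cc(OC)c2OC)c(O)c3c(OC)c(OC)cc(OC)c3c1O | intermediate (not isolated)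
36 | (2R,3Z)-2-ethyl-2-[(2-ethyl-5,6,8-trimethoxy-1,4-naphthoquinon-3-yl)oxy]-4-(2,3,5-trimethoxyphenyl)but-3-enoic acid | CCC1=C(O[C@](C(=O)O)(CC)/C=C\c2cc(OC)cc(OC)c2OC)C(=O)c3c(OC)c(OC)cc(OC)c3C1=O | intermediate
37 | mixed trifluoroacetic anhydride of 36 | CCC1=C(O[C@](C(=O)OC(=O)C(F)(F)F)(CC)/C=C\c2cc(OC)cc(OC)c2OC)C(=O)c3c(OC)c(OC)cc(OC)c3C1=O | intermediate (not isolated)
38 | (R)-2-ethyl-2-[(2-ethyl-5,6,8-trimethoxy-1,4-naphthoquinon-3-yl)oxy]-5,6,8-trimethoxynaphthalen-1(2H)-one | CCC1=C(O[C@]2(CC)C=Cc3c(OC)c(OC)cc(OC)c3C2=O)C(=O)c4c(OC)c(OC)cc(OC)c4C1=O | intermediate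
39 | (2R)-2-ethyl-2-[(2-ethyl-5,6,8-trimethoxy-1,4-naphthoquinon-3-yl)oxy]-3,4-dihydroxy-5,6,8-trimethoxy-3,4-dihydronaphthalen-1(2H)-one (cis-diol, both diastereomers) | CCC1=C(O[C@]2(CC)C(O)C(O)c3c(OC)c(OC)cc(OC)c3C2=O)C(=O)c4c(OC)c(OC)cc(OC)c4C1=O | intermediate
40 | (S)-3-ethyl-3-[(2-ethyl-5,6,8-trimethoxy-1,4-naphthoquinon-3-yl)oxy]-5,7,8-trimethoxynaphthalene-1,2,4(3H)-trione | CCC1=C(O[C@]2(CC)C(=O)C(=O)c3c(OC)c(OC)cc(OC)c3C2=O)C(=O)c4c(OC)c(OC)cc(OC)c4C1=O | intermediate
41 | (S)-3-ethyl-3-[(2-ethyl-5,6,8-trihydroxy-1,4-naphthoquinon-3-yl)oxy]-5,7,8-trihydroxynaphthalene-1,2,4(3H)-trione (CNP0325426.1) | CCC1=C(O[C@]2(CC)C(=O)C(=O)c3c(O)c(O)cc(O)c3C2=O)C(=O)c4c(O)c(O)cc(O)c4C1=O | target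

## Step count and least certain steps

Total: 24 steps. Longest linear sequence: 18 steps (1, 2, 3, 4, 6, 10–14, 17–24, counted from compound 1). The squarate branch (steps 7–9), the keto ester (step 5) and the diene (steps 15–16) are side branches.

**Step 17 (key step).** The most likely failure is loss of regiocontrol or of reactivity. The alkoxy group on the other double bond opposes the orientation the bromine dictates, and the extra 4-methoxy group on the diene may slow the addition or divert the intermediate to simple substitution of bromide.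
Fallback: ring B is brought in as a preformed arene. Aryl bromide 4 is converted by bromine–lithium exchange (n-BuLi, THF, –78 °C) into the aryllithium and added to squarate ester 16. This gives tert-butyl (2R)-2-ethyl-2-{[2-ethyl-4-hydroxy-3-oxo-4-(2,3,5-trimethoxyphenyl)cyclobut-1-en-1-yl]oxy}-4-(2,3,5-trimethoxyphenyl)but-3-ynoate F1. Heating F1 in xylene gives, by ring expansion onto the single free ortho carbon, tert-butyl (R)-2-ethyl-2-[(2-ethyl-1,4-dihydroxy-5,6,8-trimethoxynaphthalen-3-yl)oxy]-4-(2,3,5-trimethoxyphenyl)but-3-ynoate F2. Oxidation of F2 with MnO2 returns to the route at 32.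

**Step 21.** The tertiary allylic C–O bond carries a good leaving group (the hydroxyquinone). Under acid it may ionise, or the acid may lactonise onto the styrene, before the acylation occurs.
Fallback: starting from 36, the acid is converted under neutral conditions with 1-chloro-N,N,2-trimethylprop-1-en-1-amine into (2R,3Z)-2-ethyl-2-[(2-ethyl-5,6,8-trimethoxy-1,4-naphthoquinon-3-yl)oxy]-4-(2,3,5-trimethoxyphenyl)but-3-enoyl chloride F5. F5 is cyclised in 1,1,1,3,3,3-hexafluoropropan-2-ol without added acid, and the route is rejoined at 38.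

**Step 13.** The brominating agent may attack the trimethoxyphenyl ring, which is also doubly activated, or oxidise the silyloxyphenol instead of substituting it.
Fallback: the bromine is introduced as a nucleophile. Starting from 21, desilylation (Bu4NF, AcOH) and MnO2 oxidation give tert-butyl (R)-2-ethyl-2-[(2-ethyl-1,4-benzoquinon-3-yl)oxy]-4-(2,3,5-trimethoxyphenyl)but-3-ynoate F3. Conjugate addition of bromide (LiBr, AcOH, THF) should occur at C6, the carbon β to the ketone-like C4 carbonyl, because the C1 carbonyl is a deactivated vinylogous ester. This gives bromohydroquinone 23, which the MnO2 stage of step 14 takes on to 24.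

**Step 20.** Over-reduction of the alkene or hydrogenolysis of the propargylic or allylic C–O bond on palladium is possible, complicated by the reversible reduction of the quinone.
Fallback: the reduction is avoided altogether. Starting from 34, the alkyne is oxidised directly with buffered KMnO4 (NaHCO3, MgSO4, aqueous acetone) to (R)-2-ethyl-2-[(2-ethyl-5,6,8-trimethoxy-1,4-naphthoquinon-3-yl)oxy]-3,4-dioxo-4-(2,3,5-trimethoxyphenyl)butanoic acid F4. Friedel–Crafts closure of F4 in P2O5/MeSO3H gives 40 directly; the stronger acid is tolerable because the quaternary carbon is then flanked by carbonyl groups. This bypasses steps 20–23.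

**Step 6.** Enantioselectivity may be insufficient for a tert-butyl keto ester with an ortho-substituted aryl alkyne, and the sense of induction has to be established.
Fallback: the lithium acetylide of 7 (n-BuLi, THF, –78 °C) is added to 9 to give racemic tert-butyl 2-ethyl-2-hydroxy-4-(2,3,5-trimethoxyphenyl)but-3-ynoate F6. The enantiomers are separated by preparative chromatography on a chiral stationary phase, and the R enantiomer is 10.

## Further compounds

F1 | step 17 | tert-butyl (2R)-2-ethyl-2-{[2-ethyl-4-hydroxy-3-oxo-4-(2,3,5-trimethoxyphenyl)cyclobut-1-en-1-yl]oxy}-4-(2,3,5-trimethoxyphenyl)but-3-ynoate (both epimers at the ring carbinol carbon) | CCC1=C(O[C@](C(=O)OC(C)(C)C)(CC)C#Cc2cc(OC)cc(OC)c2OC)C(O)(c2cc(OC)cc(OC)c2OC)C1=O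
F2 | step 17 | tert-butyl (R)-2-ethyl-2-[(2-ethyl-1,4-dihydroxy-5,6,8-trimethoxynaphthalen-3-yl)oxy]-4-(2,3,5-trimethoxyphenyl)but-3-ynoate | CCc1c(O[C@](C(=O)OC(C)(C)C)(CC)C#Cc2cc(OC)cc(OC)c2OC)c(O)c2c(OC)c(OC)cc(OC)c2c1O
F3 | step 13 | tert-butyl (R)-2-ethyl-2-[(2-ethyl-1,4-benzoquinon-3-yl)oxy]-4-(2,3,5-trimethoxyphenyl)but-3-ynoate | CCC1=C(O[C@](C(=O)OC(C)(C)C)(CC)C#Cc2cc(OC)cc(OC)c2OC)C(=O)C=CC1=O
F4 | step 20 | (R)-2-ethyl-2-[(2-ethyl-5,6,8-trimethoxy-1,4-naphthoquinon-3-yl)oxy]-3,4-dioxo-4-(2,3,5-trimethoxyphenyl)butanoic acid | CCC1=C(O[C@](C(=O)O)(CC)C(=O)C(=O)c2cc(OC)cc(OC)c2OC)C(=O)c3c(OC)c(OC)cc(OC)c3C1=O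
F5 | step 21 | (2R,3Z)-2-ethyl-2-[(2-ethyl-5,6,8-trimethoxy-1,4-naphthoquinon-3-yl)oxy]-4-(2,3,5-trimethoxyphenyl)but-3-enoyl chloride | CCC1=C(O[C@](C(=O)Cl)(CC)/C=C\c2cc(OC)cc(OC)c2OC)C(=O)c3c(OC)c(OC)cc(OC)c3C1=O
F6 | step 6 | racemic tert-butyl 2-ethyl-2-hydroxy-4-(2,3,5-trimethoxyphenyl)but-3-ynoate | CCC(O)(C#Cc1cc(OC)cc(OC)c1OC)C(=O)OC(C)(C)C
A1 | alternative 1 | bis(2-ethyl-5,6,8-trimethoxy-1,4-naphthoquinon-3-yl) ether | CCC1=C(OC2=C(CC)C(=O)c3c(OC)cc(OC)c(OC)c3C2=O)C(=O)c4c(OC)c(OC)cc(OC)c4C1=O
A2 | alternative 1 | hexamethyl ether of the target, (S)-3-ethyl-3-[(2-ethyl-5,6,8-trimethoxy-1,4-naphthoquinon-3-yl)oxy]-5,7,8-trimethoxynaphthalene-1,2,4(3H)-trione | CCC1=C(O[C@]2(CC)C(=O)C(=O)c3c(OC)c(OC)cc(OC)c3C2=O)C(=O)c2c(OC)c(OC)cc(OC)c2C1=O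
A3 | alternative 2 | 3,4,6-trimethoxy-2-(3-oxopentyl)benzaldehyde | CCC(=O)CCc1c(OC)c(OC)cc(OC)c1C=O
A4 | alternative 2 | (R)-2-ethyl-2-hydroxy-5,6,8-trimethoxy-3,4-dihydronaphthalen-1(2H)-one | O[C@]1(CC)CCc2c(OC)c(OC)cc(OC)c2C1=O
A5 | alternative 3 | ethyl (2R)-2-ethyl-2-{[2-ethyl-4-hydroxy-3-oxo-4-(2,3,5-trimethoxyphenyl)cyclobut-1-en-1-yl]oxy}-4-(2,3,5-trimethoxyphenyl)but-3-ynoate | CCC1=C(O[C@](C(=O)OCC)(CC)C#Cc2cc(OC)cc(OC)c2OC)C(O)(c2cc(OC)cc(OC)c2OC)C1=O
A6 | alternative 3 | ethyl (R)-2-ethyl-2-[(2-ethyl-1,4-dihydroxy-5,6,8-trimethoxynaphthalen-3-yl)oxy]-4-(2,3,5-trimethoxyphenyl)but-3-ynoate | CCc1c(O[C@](C(=O)OCC)(CC)C#Cc2cc(OC)cc(OC)c2OC)c(O)c2c(OC)c(OC)cc(OC)c2c1O
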